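Ring C is cut at C3–C4 and O1–C2. This is possible because C3, the carbon that carries ring B, corresponds to the α-carbon of an arylacetaldehyde, and C4 to the carboxyl carbon of a ring A salicylic acid whose ortho oxygen is O1. In a single flask the morpholine enamine of the ring B acetaldehyde is C-acylated by an O-acetylsalicyloyl chloride (C3–C4); the acetates are then cleaved and the ortho phenol displaces morpholine at C2 (O1–C2), closing ring C. The precursors are 2,4-diacetoxy-6-methoxybenzoyl chloride and the (E)-β-morpholinostyrene built on the MOM-protected 8-hydroxy-2,2-dimethylchromene; one acid step then releases the target.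

Key step: step 10

Remark: the target has no stereocentre; the enamine and enaminone double bonds are drawn E, and their geometry has no influence on the ring closure.

Step 1
Reactants: 1 5-methoxyresorcinol
Product: 3 2,4-dihydroxy-6-methoxybenzaldehyde, via iminium chloride 2 (not isolated)
Conditions: POCl3 (1.1 equiv), DMF, MeCN, 0 °C → rt; then H2O, 50 °C
Reagents that add atoms: N,N-dimethylformamide, CN(C)C=O; water, O
Why: Vilsmeier–Haack formylation: the chloroiminium ion should attack C4/C6 (para to one hydroxyl, two equivalent sites) in preference to C2, and hydrolysis of iminium salt 2 releases the aldehyde, the minor 2,6-dihydroxy-4-methoxy isomer being removed by crystallisation.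

Step 2
Reactants: 3 2,4-dihydroxy-6-methoxybenzaldehyde
Product: 4 4-formyl-5-methoxy-1,3-phenylene diacetate
Conditions: Ac2O, pyridine, DMAP (cat.), CH2Cl2, 0 °C → rt
Reagents that add atoms: acetic anhydride, CC(=O)OC(C)=O
Why: DMAP-catalysed O-acetylation of both phenols, including the hydrogen-bonded ortho one, which shields the ring from chlorination in step 3 and installs the ortho acetate that later becomes O1.

Step 3
Reactants: 4 4-formyl-5-methoxy-1,3-phenylene diacetate
Product: 5 2,4-diacetoxy-6-methoxybenzoic acid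
Conditions: NaClO2, NaH2PO4, 2-methylbut-2-ene, t-BuOH/THF/H2O, 0 °C → rt
Reagents that add atoms: sodium chlorite, [Na+].[O-]Cl=O
Why: Pinnick oxidation: chlorous acid converts the hindered aryl aldehyde into the acid in a mildly acidic buffer that leaves aryl acetates intact, while the alkene traps hypochlorous acid.

Step 4
Reactants: 5 2,4-diacetoxy-6-methoxybenzoic acid
Product: 6 2,4-diacetoxy-6-methoxybenzoyl chloride
Conditions: (COCl)2, DMF (cat.), CH2Cl2, 0 °C → rt; evaporate from toluene, use crude
Reagents that add atoms: oxalyl chloride, O=C(Cl)C(=O)Cl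
Why: Acid chloride formation through the chloroiminium species from oxalyl chloride and DMF, as for O-acetylsalicyloyl chloride itself, with only volatile by-products so that the crude chloride can be used directly.

Step 5
Reactants: 7 diphenylphosphine oxide; 8 morpholine
Product: 9 (morpholinomethyl)diphenylphosphine oxide
Conditions: (CH2O)n, toluene, 90 °C
Reagents that add atoms: paraformaldehyde (as formaldehyde), C=O
Why: Phospha-Mannich (Kabachnik–Fields-type) condensation in which the iminium ion from morpholine and formaldehyde is captured by the P–H bond of the secondary phosphine oxide.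

Step 6
Reactants: 10 3,4-dihydroxybenzaldehyde; 11 3-chloro-3-methylbut-1-yne
Product: 12 3-hydroxy-4-[(2-methylbut-3-yn-2-yl)oxy]benzaldehyde
Conditions: K2CO3 (1.0 equiv), KI (cat.), CuI (cat.), DMF, 60 °C, N2
Reagents that add atoms: none
Why: Copper-assisted O-alkylation of a phenoxide by a tertiary propargylic chloride: one equivalent of carbonate ionises only the more acidic 4-OH (para to the formyl group), and the reactive copper acetylide-derived electrophile is captured by that phenoxide, so the ether should form at O4.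

Step 7
Reactants: 12 3-hydroxy-4-[(2-methylbut-3-yn-2-yl)oxy]benzaldehyde
Product: 13 3-(methoxymethoxy)-4-[(2-methylbut-3-yn-2-yl)oxy]benzaldehyde
Conditions: MOMCl, i-Pr2NEt, CH2Cl2, 0 °C → rt
Reagents that add atoms: chloromethyl methyl ether, COCCl
Why: Williamson-type O-alkylation of the remaining phenol, giving a MOM ether that tolerates heat, organolithium and amine reagents and is removed by acid at the end.

Step 8
Reactants: 13 3-(methoxymethoxy)-4-[(2-methylbut-3-yn-2-yl)oxy]benzaldehyde
Product: 16 8-(methoxymethoxy)-2,2-dimethyl-2H-chromene-6-carbaldehyde, via allenyl phenol 14 (not isolated), via quinone methide 15 (not isolated)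
Conditions: PhNEt2, 190 °C
Reagents that add atoms: none
Why: Aromatic propargyl Claisen rearrangement to C5, the only free ortho carbon, gives allenyl phenol 14, whose 1,5-hydrogen shift to quinone methide 15 and oxa-6π electrocyclisation close the 2,2-dimethylpyran ring, as is general for aryl 1,1-dimethylpropargyl ethers.

Step 9
Reactants: 16 8-(methoxymethoxy)-2,2-dimethyl-2H-chromene-6-carbaldehyde; 9 (morpholinomethyl)diphenylphosphine oxide
Product: 18 (E)-4-{2-[8-(methoxymethoxy)-2,2-dimethyl-2H-chromen-6-yl]vinyl}morpholine, via phosphine oxide adduct 17 (not isolated)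
Conditions: 9, n-BuLi, THF, −78 °C; then 16, −78 → 0 °C; then KOtBu, rt; filter under N2, use crude
Reagents that add atoms: none
Why: Horner–Wittig olefination: the lithiated α-aminomethyl phosphine oxide adds to the non-enolisable aldehyde to give adduct 17, and its potassium alkoxide eliminates diphenylphosphinate to give the aryl-conjugated enamine, expected as the more stable E isomer.

Step 10
Reactants: 6 2,4-diacetoxy-6-methoxybenzoyl chloride; 18 (E)-4-{2-[8-(methoxymethoxy)-2,2-dimethyl-2H-chromen-6-yl]vinyl}morpholine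
Product: 22 7-hydroxy-5-methoxy-3-[8-(methoxymethoxy)-2,2-dimethyl-2H-chromen-6-yl]-4H-chromen-4-one, via diacetoxy enaminone 19 (not isolated), via hydroxy enaminone 20 (not isolated), via isoflavone 7-acetate 21 (not isolated)
Conditions: Et3N (1.5 equiv), CH2Cl2, 0 °C → rt; then morpholine 8 (2.5 equiv), 40 °C; then AcOH, 40 °C
Reagents that add atoms: none
Why: The β-carbon of enamine 18, which carries ring B, attacks the aroyl chloride and Et3N deprotonates the resulting iminium ion, giving enaminone 19 and the C3–C4 bond (Stork-type enamine C-acylation). Morpholine then removes the aryl acetates by aminolysis, and the freed ortho phenol of 20 adds to the aminomethylene carbon and expels morpholine, acetic acid protonating the leaving amine, which forms O1–C2 by conjugate addition–elimination. The closest known reaction type is chromone formation from enamines and O-acetylsalicyloyl chlorides, and the ring closure is the one that operates when 2-hydroxydeoxybenzoins are treated with formamide acetals. Ring C closes in a 6-endo-trig mode and no stereocentre is created. The step needs C- rather than N-acylation and a 3-aryl rather than a 2-aryl chromone: N-acylation of a tertiary enamine is reversible while C-acylation is locked by deprotonation, and the enamine polarity places ring B on C3. Only the ortho oxygen can reach C2, and because both acetates are cleaved in the same flask no discrimination between them is required.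

Step 11
Reactants: 22 7-hydroxy-5-methoxy-3-[8-(methoxymethoxy)-2,2-dimethyl-2H-chromen-6-yl]-4H-chromen-4-one
Product: 23 glycyrrhizaisoflavone B, 7-hydroxy-3-(8-hydroxy-2,2-dimethyl-2H-chromen-6-yl)-5-methoxy-4H-chromen-4-one
Conditions: 3 M HCl, MeOH/THF, 45 °C
Reagents that add atoms: none
Why: Acid-catalysed methanolysis of the MOM acetal, standard for pyrano-isoflavonoids; the aryl methyl ether, the chromone and the 2,2-dimethylchromene are expected to survive dilute HCl at this temperature.

Compound list
1 | 5-methoxyresorcinol | COc1cc(O)cc(O)c1 | starting material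
2 | (2,4-dihydroxy-6-methoxybenzylidene)dimethylammonium chloride | C[N+](C)=Cc1c(O)cc(O)cc1OC.[Cl-] | intermediate
3 | 2,4-dihydroxy-6-methoxybenzaldehyde | COc1cc(O)cc(O)c1C=O | intermediate
4 | 4-formyl-5-methoxy-1,3-phenylene diacetate | COc1cc(OC(C)=O)cc(OC(C)=O)c1C=O | intermediate
5 | 2,4-diacetoxy-6-methoxybenzoic acid | COc1cc(OC(C)=O)cc(OC(C)=O)c1C(=O)O | intermediate
6 | 2,4-diacetoxy-6-methoxybenzoyl chloride | COc1cc(OC(C)=O)cc(OC(C)=O)c1C(=O)Cl | intermediate
7 | diphenylphosphine oxide | O=[PH](c1ccccc1)c1ccccc1 | starting material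
8 | morpholine | C1COCCN1 | starting material
9 | (morpholinomethyl)diphenylphosphine oxide | O=P(CN1CCOCC1)(c1ccccc1)c1ccccc1 | intermediate
10 | 3,4-dihydroxybenzaldehyde | O=Cc1ccc(O)c(O)c1 | starting material
11 | 3-chloro-3-methylbut-1-yne | C#CC(C)(C)Cl | starting material
12 | 3-hydroxy-4-[(2-methylbut-3-yn-2-yl)oxy]benzaldehyde | O=Cc1ccc(OC(C)(C)C#C)c(O)c1 | intermediate
13 | 3-(methoxymethoxy)-4-[(2-methylbut-3-yn-2-yl)oxy]benzaldehyde | O=Cc1ccc(OC(C)(C)C#C)c(OCOC)c1 | intermediate
14 | 4-hydroxy-3-(methoxymethoxy)-5-(3-methylbuta-1,2-dien-1-yl)benzaldehyde | O=Cc1cc(OCOC)c(O)c(C=C=C(C)C)c1 | intermediate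
15 | (Z)-5-(methoxymethoxy)-3-(3-methylbut-2-en-1-ylidene)-4-oxocyclohexa-1,5-diene-1-carbaldehyde (ortho-quinone methide, vinyl group cis to the ring carbonyl) | O=CC1=C/C(=C/C=C(C)C)C(=O)C(OCOC)=C1 | intermediate
16 | 8-(methoxymethoxy)-2,2-dimethyl-2H-chromene-6-carbaldehyde | COCOc1cc(C=O)cc2C=CC(C)(C)Oc12 | intermediate
17 | lithium 2-(diphenylphosphoryl)-1-[8-(methoxymethoxy)-2,2-dimethyl-2H-chromen-6-yl]-2-morpholinoethan-1-olate (racemic, both diastereomers) | [Li+].[O-]C(c1cc(OCOC)c2OC(C)(C)C=Cc2c1)C(N1CCOCC1)P(=O)(c1ccccc1)c1ccccc1 | intermediate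
18 | (E)-4-{2-[8-(methoxymethoxy)-2,2-dimethyl-2H-chromen-6-yl]vinyl}morpholine | COCOc1cc(/C=C/N2CCOCC2)cc2C=CC(C)(C)Oc12 | intermediate
19 | 4-{(E)-2-[8-(methoxymethoxy)-2,2-dimethyl-2H-chromen-6-yl]-3-morpholinoacryloyl}-5-methoxy-1,3-phenylene diacetate | COc1cc(OC(C)=O)cc(OC(C)=O)c1C(=O)/C(=C/N1CCOCC1)c1cc(OCOC)c2OC(C)(C)C=Cc2c1 | intermediate
20 | 3-hydroxy-5-methoxy-4-{(E)-2-[8-(methoxymethoxy)-2,2-dimethyl-2H-chromen-6-yl]-3-morpholinoacryloyl}phenyl acetate | COc1cc(OC(C)=O)cc(O)c1C(=O)/C(=C/N1CCOCC1)c1cc(OCOC)c2OC(C)(C)C=Cc2c1 | intermediate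
21 | 5-methoxy-3-[8-(methoxymethoxy)-2,2-dimethyl-2H-chromen-6-yl]-4-oxo-4H-chromen-7-yl acetate | COc1cc(OC(C)=O)cc2occ(-c3cc(OCOC)c4OC(C)(C)C=Cc4c3)c(=O)c12 | intermediate
22 | 7-hydroxy-5-methoxy-3-[8-(methoxymethoxy)-2,2-dimethyl-2H-chromen-6-yl]-4H-chromen-4-one | COc1cc(O)cc2occ(-c3cc(OCOC)c4OC(C)(C)C=Cc4c3)c(=O)c12 | intermediate
23 | glycyrrhizaisoflavone B, 7-hydroxy-3-(8-hydroxy-2,2-dimethyl-2H-chromen-6-yl)-5-methoxy-4H-chromen-4-one | COc1cc(O)cc2occ(-c3cc(O)c4c(c3)C=CC(C)(C)O4)c(=O)c12 | target

Total step count: 11.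
Longest linear sequence: 6 steps (steps 6, 7, 8, 9, 10, 11; the ring A branch, steps 1, 2, 3, 4, 10, 11, is equally long).

Steps most likely to fail

Step 10. C-acylation of the weakly nucleophilic, aryl-conjugated enamine by the doubly ortho-substituted aroyl chloride may be slow, so that hydrolysis of the enamine by adventitious moisture or decomposition of the acid chloride overtakes C–C bond formation. The fallback sets out from 16 and comes back to the route at 23; it makes the C3–ring B bond by oxidative aryl migration in a chalcone. Commercial 1-(2,4-dihydroxy-6-methoxyphenyl)ethanone F1 is treated with MOMCl and K2CO3 in acetone to give 1-[2-hydroxy-6-methoxy-4-(methoxymethoxy)phenyl]ethanone F2, the chelated 2-hydroxyl staying free. Claisen–Schmidt condensation of F2 with 16 (KOH, EtOH, rt) should give (E)-1-[2-hydroxy-6-methoxy-4-(methoxymethoxy)phenyl]-3-[8-(methoxymethoxy)-2,2-dimethyl-2H-chromen-6-yl]prop-2-en-1-one F3. Tl(NO3)3·3H2O in MeOH/HC(OMe)3 should then move ring B from the β- to the α-carbon and give 1-[2-hydroxy-6-methoxy-4-(methoxymethoxy)phenyl]-3,3-dimethoxy-2-[8-(methoxymethoxy)-2,2-dimethyl-2H-chromen-6-yl]propan-1-one F4. HCl in MeOH at 50 °C closes ring C with loss of methanol and removes both MOM groups, giving 23.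

Step 6. Etherification may occur at the 3-oxygen or at both catechol oxygens, and the free catechol may be oxidised in the presence of copper. The fallback sets out from 10 and comes back at 13; it fixes the regiochemistry with a well-behaved primary electrophile before the tertiary propargyl group is introduced. Allyl bromide, NaHCO3 and NaI in DMF at 40 °C should give 4-(allyloxy)-3-hydroxybenzaldehyde F5; MOMCl/i-Pr2NEt gives 4-(allyloxy)-3-(methoxymethoxy)benzaldehyde F6; Pd(PPh3)4 (zerovalent palladium, catalytic) with morpholine removes the allyl group to give 4-hydroxy-3-(methoxymethoxy)benzaldehyde F7. Its only phenol is then etherified with 11 under the conditions of step 6 to give 13.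

Step 9. Elimination from the phosphine oxide adduct may stop short, or the enamine may hydrolyse while the phosphinate salts are removed. The fallback sets out from 16 and comes back at 18; it builds the arylacetaldehyde first and forms the enamine by salt-free condensation. Corey–Chaykovsky epoxidation (trimethylsulfonium iodide, NaH, DMSO/THF) should give 2-[8-(methoxymethoxy)-2,2-dimethyl-2H-chromen-6-yl]oxirane F8; Meinwald rearrangement with InCl3 (cat.) in THF gives 2-[8-(methoxymethoxy)-2,2-dimethyl-2H-chromen-6-yl]acetaldehyde F9; condensation with morpholine over K2CO3 in toluene, followed only by filtration and evaporation, gives 18.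

Further compounds
F1 | step 10 | 1-(2,4-dihydroxy-6-methoxyphenyl)ethanone | CC(=O)c1c(O)cc(O)cc1OC
F2 | step 10 | 1-[2-hydroxy-6-methoxy-4-(methoxymethoxy)phenyl]ethanone | CC(=O)c1c(O)cc(OCOC)cc1OC
F3 | step 10 | (E)-1-[2-hydroxy-6-methoxy-4-(methoxymethoxy)phenyl]-3-[8-(methoxymethoxy)-2,2-dimethyl-2H-chromen-6-yl]prop-2-en-1-one | COCOc1cc(O)c(C(=O)/C=C/c2cc(OCOC)c3OC(C)(C)C=Cc3c2)c(OC)c1
F4 | step 10 | 1-[2-hydroxy-6-methoxy-4-(methoxymethoxy)phenyl]-3,3-dimethoxy-2-[8-(methoxymethoxy)-2,2-dimethyl-2H-chromen-6-yl]propan-1-one (racemic) | COCOc1cc(O)c(C(=O)C(C(OC)OC)c2cc(OCOC)c3OC(C)(C)C=Cc3c2)c(OC)c1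
F5 | step 6 | 4-(allyloxy)-3-hydroxybenzaldehyde | C=CCOc1ccc(C=O)cc1O
F6 | step 6 | 4-(allyloxy)-3-(methoxymethoxy)benzaldehyde | C=CCOc1ccc(C=O)cc1OCOC
F7 | step 6 | 4-hydroxy-3-(methoxymethoxy)benzaldehyde | COCOc1cc(C=O)ccc1O
F8 | step 9 | 2-[8-(methoxymethoxy)-2,2-dimethyl-2H-chromen-6-yl]oxirane (racemic) | COCOc1cc(C2CO2)cc2C=CC(C)(C)Oc12
F9 | step 9 | 2-[8-(methoxymethoxy)-2,2-dimethyl-2H-chromen-6-yl]acetaldehyde | COCOc1cc(CC=O)cc2C=CC(C)(C)Oc12
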